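**Plan**

Locants for all bicyclic compounds (Ar = 3,4-dimethoxyphenyl): C1 allyl bridgehead, C2 CH2, C3 CH(OMe), C4 C=O, C5 OMe bridgehead, C6 CH-Ar, C7 CH-Me, C8 CH-OAc bridge; the target is (1S,3S,5S,6S,7R,8S).
Retrosynthesis: C3 is excised first (bonds C2-C3 and C3-C4), leaving a norbornanone. Its ketone C4 lies between C2H2 and the fully substituted bridgehead C5, so only the C2=C4 enol silane can form and a carbene carbon can re-enter only between C2 and C4.
Next C5-C6 and C1-C7 are cut ([4+2]) to (E)-3,4-dimethoxycinnamaldehyde and a 5,5-dimethoxycyclopentadiene (silyl dienol ether), made from cyclopent-4-ene-1,3-dione by ketalisation, oxygenation at the future C5 and conjugate allylation.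
Forward: the cyclopentenone is elaborated, the Diels-Alder reaction closes the norbornene, and dibromocarbene insertion enlarges ring C1-C2-C4-C5-C8 to the six-membered ring of the bicyclo[3.2.1]octane; C3-OMe and C8-OAc follow.
Stereochemistry: C1, C5, C6 and C7 come from the amine-catalysed exo-formyl Diels-Alder step, C8 from hydride delivered by the C7 hydroxymethyl group, and C3 from enolate protonation on the face of the free C8-OH.

Key step: step 13

Assumption: the usual shielding model for diarylprolinol silyl ether iminium ions applies, so the S-configured catalyst leaves the Si face of the enal β-carbon open; if the sense were reversed, its enantiomer would be used.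

**Route**

Step 1
Reactants: 1 cyclopent-4-ene-1,3-dione
Product: 2 4,4-dimethoxycyclopent-2-en-1-one
Conditions: HC(OMe)3 (1.2 equiv), MeOH, p-TsOH (2 mol %), 0 °C → rt
Reagents that add atoms: trimethyl orthoformate, COC(OC)OC
Why: Acid-catalysed ketalisation with an orthoester as water scavenger; the two carbonyls of 1 are equivalent, and after the first ketalisation the remaining one is an ordinary, less electrophilic enone carbonyl, so the reaction should stop at the monoketal.

Step 2
Reactants: 2 4,4-dimethoxycyclopent-2-en-1-one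
Product: 4 5-hydroxy-4,4-dimethoxycyclopent-2-en-1-one (racemic), via potassium enolate 3 (not isolated)
Conditions: KN(SiMe3)2, THF, −78 °C; then 2-(phenylsulfonyl)-3-phenyloxaziridine, −78 °C
Reagents that add atoms: 2-(phenylsulfonyl)-3-phenyloxaziridine, O=S(=O)(c1ccccc1)N1OC1c1ccccc1
Why: Enolate oxidation by an N-sulfonyloxaziridine; C5 carries the only enolisable hydrogens of 2, the low temperature should suppress loss of methoxide from the β-ketal, and the new stereocentre is racemic and is erased in step 6.

Step 3
Reactants: 4 5-hydroxy-4,4-dimethoxycyclopent-2-en-1-one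
Product: 5 4,4,5-trimethoxycyclopent-2-en-1-one (racemic)
Conditions: MeI, Ag2O, MeCN, rt, dark
Reagents that add atoms: iodomethane, CI
Why: Purdie methylation etherifies the α-hydroxy ketone without a strong base, so neither α-ketol rearrangement nor β-elimination of a ketal methoxy group should intervene.

Step 4
Reactants: 5 4,4,5-trimethoxycyclopent-2-en-1-one; 6 allylmagnesium bromide (CH2=CHCH2MgBr, commercial solution in Et2O)
Product: 7 trimethyl[(3-allyl-4,4,5-trimethoxycyclopent-1-en-1-yl)oxy]silane (racemic mixture of diastereomers)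
Conditions: CuBr·SMe2 (1.1 equiv), Me3SiCl, THF, −78 °C
Reagents that add atoms: chlorotrimethylsilane, C[Si](C)(C)Cl
Why: Conjugate addition of an allylcopper reagent accelerated by Me3SiCl, which traps the enolate regiospecifically as the enol silane; allyl enters at the β-carbon next to the ketal, and the diastereomer ratio is irrelevant because both sp3 centres are flattened in steps 5 and 6.

Step 5
Reactants: 7 trimethyl[(3-allyl-4,4,5-trimethoxycyclopent-1-en-1-yl)oxy]silane
Product: 8 3-allyl-4,4,5-trimethoxycyclopent-2-en-1-one (racemic)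
Conditions: Pd(OAc)2 (10 mol %), O2 (1 atm), DMSO, rt
Reagents that add atoms: none
Why: Saegusa-Ito oxidation; the palladium enolate can undergo β-hydride elimination only towards the allyl-bearing carbon, which restores the enone with allyl on its β-carbon, while the pendant alkene could interfere only by closing a four-membered ring.

Step 6
Reactants: 8 3-allyl-4,4,5-trimethoxycyclopent-2-en-1-one
Product: 10 tert-butyl[(4-allyl-2,3,3-trimethoxycyclopenta-1,4-dien-1-yl)oxy]dimethylsilane, via lithium dienolate 9 (not isolated)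
Conditions: LiN(iPr)2, THF, −78 °C; then TBSOTf, −78 °C; non-aqueous work-up, used at once
Reagents that add atoms: tert-butyldimethylsilyl trifluoromethanesulfonate, CC(C)(C)[Si](C)(C)OS(=O)(=O)C(F)(F)F
Why: Kinetic deprotonation of the enone at the methoxy-bearing α'-carbon (in preference to the γ-methylene) and O-silylation give the cross-conjugated dienol silyl ether, a 5,5-dimethoxycyclopentadiene that cannot isomerise by 1,5-hydrogen shift because its sp3 ring carbon bears no hydrogen.

Step 7
Reactants: 10 tert-butyl[(4-allyl-2,3,3-trimethoxycyclopenta-1,4-dien-1-yl)oxy]dimethylsilane; 11 (E)-3-(3,4-dimethoxyphenyl)prop-2-enal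
Product: 12 norbornene cycloadduct: C1 allyl, C2=C4 enol silane (OTBS on C4), C5 OMe, C6 endo Ar (6S), C7 exo CHO, C8(OMe)2
Conditions: (S)-2-[bis(3,5-bis(trifluoromethyl)phenyl)(triethylsilyloxy)methyl]pyrrolidine (20 mol %), 4-nitrobenzoic acid (20 mol %), toluene, 0 °C
Reagents that add atoms: none
Why: Iminium-activated Diels-Alder reaction in which the enol-silane terminus C5 of the diene bonds to the Si face of the iminium β-carbon (the other face is covered by the diarylsilyloxymethyl group) and the α-carbon closes on C1; the E geometry gives the trans Ar/CHO pair, and the exo-directing catalyst together with the clash between an exo aryl group and the C8 methoxy group should place Ar endo and CHO exo, which sets C1, C5, C6 and C7 together.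

Step 8
Reactants: 12 norbornene cycloadduct
Product: 13 norbornane-4,8-dione: C1 allyl, C5 OMe, C6 endo Ar, C7 exo CHO
Conditions: CF3CO2H-H2O (4:1), CH2Cl2, 0 °C → rt
Reagents that add atoms: water, O
Why: Aqueous acid hydrolyses the enol silane to the C4 ketone and the strained C8 dimethyl ketal to the ketone (acetal hydrolysis), and the formyl group should stay exo because epimerisation at C7 would place it cis to the endo aryl group.

Step 9
Reactants: 13 norbornane-4,8-dione aldehyde
Product: 15 diol ketone (C7 exo CH2OH; C8 OH syn to the C2-C4 bridge; C4 ketone), via hydroxymethyl dione 14 (not isolated)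
Conditions: Me4NBH(OAc)3 (2.2 equiv), AcOH-MeCN (1:1), −20 °C → 0 °C
Reagents that add atoms: none
Why: Triacetoxyborohydride reduces only the aldehyde intermolecularly; the exo hydroxymethyl group, which lies syn to C8, then exchanges onto boron and delivers hydride to the C8 carbonyl from the C6-C7 side (Saksena-Evans directed reduction), so the C8 hydroxyl points towards the C2-C4 bridge as in the target, and the reagent is held near two equivalents so the new C8-OH does not in turn direct reduction of C4.

Step 10
Reactants: 15 diol ketone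
Product: 16 primary tosylate (C7 exo CH2OTs; C8 OH; C4 ketone)
Conditions: TsCl (1.1 equiv), pyridine, CH2Cl2, 0 °C
Reagents that add atoms: p-toluenesulfonyl chloride, Cc1ccc(cc1)S(=O)(=O)Cl
Why: Sulfonylation distinguishes the unhindered primary alcohol from the C8 alcohol, which is secondary and flanked by two quaternary bridgeheads, and the C8 oxygen points away from C7, so no cyclic ether can form.

Step 11
Reactants: 16 primary tosylate
Product: 17 bis-silyl tosylate (C8 OTBS; C2=C4 enol silane with OTBS on C4; C7 exo CH2OTs)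
Conditions: TBSOTf (2.5 equiv), Et3N, CH2Cl2, 0 °C → rt
Reagents that add atoms: tert-butyldimethylsilyl trifluoromethanesulfonate, CC(C)(C)[Si](C)(C)OS(=O)(=O)C(F)(F)F
Why: The silyl triflate silylates the hindered C8 alcohol and, by soft enolisation with Et3N, converts the C4 ketone into its enol silane, which can only be C2=C4 because C5 is a quaternary bridgehead.

Step 12
Reactants: 17 bis-silyl tosylate
Product: 18 norbornene enol silane: C1 allyl, C2=C4 (OTBS on C4), C5 OMe, C6 endo Ar, C7 exo Me, C8 OTBS syn to C2=C4
Conditions: LiEt3BH, THF, 0 °C → rt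
Reagents that add atoms: none
Why: SN2 displacement of the primary tosylate by hydride gives the C7 methyl group; the ketone is masked as the enol silane, and the polar mechanism avoids a primary radical that could cyclise onto the allyl group.

Step 13
Reactants: 18 norbornene enol silane; 19 bromoform
Product: 21 3-bromobicyclo[3.2.1]oct-2-en-4-one (C1 allyl; C5 OMe; C6 Ar; C7 Me; C8 OTBS), via siloxy dibromocyclopropane 20 (not isolated)
Conditions: CHBr3 (1.5 equiv), KOtBu (3 equiv), pentane, −20 °C → rt
Reagents that add atoms: none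
Why: Deprotonation of bromoform and α-elimination give dibromocarbene, which adds in a concerted cheletropic [2+1] step to the C2=C4 enol silane, bonding first at the nucleophilic C2, to form 20. In 20 one bromine is necessarily cis to the ring bonds C1-C2 and C4-C5, so it can ionise with disrotatory two-electron electrocyclic cleavage of the shared C2-C4 bond, driven by the siloxy group and the strain of the norbornane-fused cyclopropane; the silyl oxocarbenium ion then gives up its silyl group to tert-butoxide and leaves bromo enone 21. The closest known reactions are the dihalocarbene enlargement of norbornene to 3,4-dihalobicyclo[3.2.1]oct-2-enes and the conversion of cyclic enol silanes into ring-enlarged 2-halo enones. The only ring closed is the three-membered one (cheletropic addition); the six-membered ring C1-C2-C3-C4-C5-C8 arises when that ring opens, and no new stereocentre survives, so the face of carbene attack does not matter. Regiochemistry needs no control because the enol silane can only be C2=C4, and chemoselectivity over the allyl group rests on the much higher nucleophilicity of the trisubstituted enol ether and a small excess of carbene.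

Step 14
Reactants: 21 3-bromobicyclo[3.2.1]oct-2-en-4-one
Product: 22 3-methoxybicyclo[3.2.1]oct-2-en-4-one (C8 OTBS)
Conditions: MeOH, CuI (10 mol %), 3,4,7,8-tetramethyl-1,10-phenanthroline (20 mol %), Cs2CO3, toluene, 80 °C
Reagents that add atoms: methanol, CO
Why: Ullmann-type copper-catalysed C-O coupling of an alkenyl bromide with an alcohol; the electron-poor C3-Br bond should react readily at copper, and the substrate has no enolisable hydrogen (C1 and C5 are quaternary) for the carbonate base to remove.

Step 15
Reactants: 22 3-methoxybicyclo[3.2.1]oct-2-en-4-one (C8 OTBS)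
Product: 23 8-hydroxy-3-methoxybicyclo[3.2.1]oct-2-en-4-one
Conditions: HF·pyridine, pyridine-THF, 0 °C → rt
Reagents that add atoms: none
Why: Fluoride cleaves the Si-O bond under buffered, non-basic conditions, so the β-hydroxy ketone (C8-OH/C4=O) is not exposed to retro-aldol cleavage and the enol ether is not hydrolysed.

Step 16
Reactants: 23 8-hydroxy-3-methoxybicyclo[3.2.1]oct-2-en-4-one
Product: 25 8-hydroxy ketone (3S; all other centres as in the target), via copper enolate 24 (not isolated)
Conditions: [(Ph3P)CuH]6 (0.5 equiv of hexamer), benzene-THF, H2O (2 equiv), rt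
Reagents that add atoms: none
Why: Conjugate reduction by the phosphine-stabilised copper hydride delivers hydride to C2 and leaves the isolated allyl alkene untouched; enolate 24 should then be protonated at C3 on the face syn to C8, because the free C8 hydroxyl sits over that face and relays the proton while the endo aryl group at C6 screens the other, which puts H syn and OMe anti to C8 (3S).

Step 17
Reactants: 25 8-hydroxy ketone
Product: 26 target, CNP0344493.1
Conditions: Ac2O, pyridine, DMAP (5 mol %), CH2Cl2, 0 °C → rt
Reagents that add atoms: acetic anhydride, CC(=O)OC(C)=O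
Why: DMAP-catalysed acylation of the hindered secondary alcohol; the mild base and low temperature should leave the kinetically set, epimerisable C3 centre untouched.

**Compound list**

1 | cyclopent-4-ene-1,3-dione | O=C1C=CC(=O)C1 | starting material
2 | 4,4-dimethoxycyclopent-2-en-1-one | COC1(OC)C=CC(=O)C1 | intermediate
3 | potassium 3,3-dimethoxycyclopenta-1,4-dien-1-olate (not isolated) | [K+].[O-]C1=CC(OC)(OC)C=C1 | intermediate
4 | 5-hydroxy-4,4-dimethoxycyclopent-2-en-1-one, racemic | O=C1C=CC(OC)(OC)C1O | intermediate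
5 | 4,4,5-trimethoxycyclopent-2-en-1-one, racemic | O=C1C=CC(OC)(OC)C1OC | intermediate
6 | allylmagnesium bromide | C=CC[Mg]Br | starting material
7 | trimethyl[(3-allyl-4,4,5-trimethoxycyclopent-1-en-1-yl)oxy]silane, racemic diastereomer mixture | C=CCC1C=C(O[Si](C)(C)C)C(OC)C1(OC)OC | intermediate
8 | 3-allyl-4,4,5-trimethoxycyclopent-2-en-1-one, racemic | C=CCC1=CC(=O)C(OC)C1(OC)OC | intermediate
9 | lithium 4-allyl-2,3,3-trimethoxycyclopenta-1,4-dien-1-olate (not isolated) | [Li+].[O-]C1=C(OC)C(OC)(OC)C(CC=C)=C1 | intermediate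
10 | tert-butyl[(4-allyl-2,3,3-trimethoxycyclopenta-1,4-dien-1-yl)oxy]dimethylsilane | C=CCC1=CC(O[Si](C)(C)C(C)(C)C)=C(OC)C1(OC)OC | intermediate
11 | (E)-3-(3,4-dimethoxyphenyl)prop-2-enal | COc1ccc(/C=C/C=O)cc1OC | starting material
12 | norbornene cycloadduct: C1 allyl, C2=C4 with OTBS on C4, C5 OMe, C6 endo Ar (6S), C7 exo CHO, C8(OMe)2 | C=CC[C@]12C=C(O[Si](C)(C)C(C)(C)C)[C@](OC)([C@H](c3ccc(OC)c(OC)c3)[C@H]1C=O)C2(OC)OC | intermediate
13 | norbornane-4,8-dione: C1 allyl, C5 OMe, C6 endo Ar, C7 exo CHO | C=CC[C@]12CC(=O)[C@](OC)([C@H](c3ccc(OC)c(OC)c3)[C@H]1C=O)C2=O | intermediate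
14 | norbornane-4,8-dione with C7 exo CH2OH (not isolated) | C=CC[C@]12CC(=O)[C@](OC)([C@H](c3ccc(OC)c(OC)c3)[C@H]1CO)C2=O | intermediate
15 | diol ketone: C4 ketone, C7 exo CH2OH, C8 OH syn to the C2-C4 bridge (H towards C6-C7) | C=CC[C@]12CC(=O)[C@](OC)([C@H](c3ccc(OC)c(OC)c3)[C@H]1CO)[C@H]2O | intermediate
16 | primary tosylate of 15 | C=CC[C@]12CC(=O)[C@](OC)([C@H](c3ccc(OC)c(OC)c3)[C@H]1COS(=O)(=O)c4ccc(C)cc4)[C@H]2O | intermediate
17 | C8 TBS ether and C2=C4 TBS enol ether of 16 | C=CC[C@]12C=C(O[Si](C)(C)C(C)(C)C)[C@](OC)([C@H](c3ccc(OC)c(OC)c3)[C@H]1COS(=O)(=O)c4ccc(C)cc4)[C@H]2O[Si](C)(C)C(C)(C)C | intermediate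
18 | norbornene enol silane: C1 allyl, C2=C4 with OTBS on C4, C5 OMe, C6 endo Ar, C7 exo Me, C8 OTBS syn to C2=C4 | C=CC[C@]12C=C(O[Si](C)(C)C(C)(C)C)[C@](OC)([C@H](c3ccc(OC)c(OC)c3)[C@H]1C)[C@H]2O[Si](C)(C)C(C)(C)C | intermediate
19 | bromoform | BrC(Br)Br | starting material
20 | siloxy dibromocyclopropane: CBr2 bridging C2 and C4 of 18, either face (not isolated) | C=CC[C@]12C3C(Br)(Br)C3(O[Si](C)(C)C(C)(C)C)[C@](OC)([C@H](c4ccc(OC)c(OC)c4)[C@H]1C)[C@H]2O[Si](C)(C)C(C)(C)C | intermediate
21 | 3-bromobicyclo[3.2.1]oct-2-en-4-one: C1 allyl, C5 OMe, C6 Ar anti to C8, C7 Me syn to C8, C8 OTBS syn to the enone bridge | C=CC[C@]12C=C(Br)C(=O)[C@](OC)([C@H](c3ccc(OC)c(OC)c3)[C@H]1C)[C@H]2O[Si](C)(C)C(C)(C)C | intermediate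
22 | 3-methoxy analogue of 21 | C=CC[C@]12C=C(OC)C(=O)[C@](OC)([C@H](c3ccc(OC)c(OC)c3)[C@H]1C)[C@H]2O[Si](C)(C)C(C)(C)C | intermediate
23 | 8-hydroxy-3-methoxybicyclo[3.2.1]oct-2-en-4-one (desilylated 22) | C=CC[C@]12C=C(OC)C(=O)[C@](OC)([C@H](c3ccc(OC)c(OC)c3)[C@H]1C)[C@H]2O | intermediate
24 | copper enolate C3=C4(OCu) of the reduced enone (not isolated) | C=CC[C@]12CC(OC)=C(O[Cu])[C@](OC)([C@H](c3ccc(OC)c(OC)c3)[C@H]1C)[C@H]2O | intermediate
25 | 8-hydroxy ketone, (1S,3S,5S,6S,7R,8S), deacetyl target | C=CC[C@]12C[C@H](OC)C(=O)[C@](OC)([C@H](c3ccc(OC)c(OC)c3)[C@H]1C)[C@H]2O | intermediate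
26 | CNP0344493.1, (1S,3S,5S,6S,7R,8S)-8-acetoxy-1-allyl-6-(3,4-dimethoxyphenyl)-3,5-dimethoxy-7-methylbicyclo[3.2.1]octan-4-one (locants as above) | C=CC[C@]12C[C@H](OC)C(=O)[C@](OC)([C@H](c3ccc(OC)c(OC)c3)[C@H]1C)[C@H]2OC(C)=O | target

**Step count and risks**

Total step count: 17. Longest linear sequence: 17 steps (from 1).

Steps most likely to fail:

Step 7. The ammonium co-catalyst may protodesilylate the dienol ether before cycloaddition, and control of the enal face or of the endo/exo orientation may be poor. Fallback: from 10 and 11 the cycloaddition is run without a chiral catalyst (toluene, 80 °C, or Eu(fod)3 at rt) to give the racemic cycloadduct F1. Its aldehyde is condensed with (1R,2R)-N,N'-dimethyl-1,2-diphenylethane-1,2-diamine (MgSO4, CH2Cl2) to two diastereomeric imidazolidines, which are separated. The 6S diastereomer, the aminal F2, is treated with the aqueous acid of step 8, which cleaves aminal, ketal and enol silane together, and the route is rejoined at 13.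

Step 13. Carbene transfer to the enol silane may be slow, because its exo face is flanked by the C8 silyloxy group and its endo face by the C6 aryl group, so cyclopropanation of the allyl group or carbene decay may take over. Fallback: from 18 the smaller zinc carbenoid (Et2Zn, CH2I2, CH2Cl2, 0 °C; Simmons-Smith reaction, Furukawa variant) gives the siloxycyclopropane F3. FeCl3 in DMF opens it by one-electron oxidation with cleavage of the same C2-C4 bond to the 2-chloro ketone F4, and NaOAc in MeOH eliminates HCl to the enone F5. Iodine with K2CO3 and catalytic DMAP in aqueous THF gives the 3-iodo enone F6, which under the conditions of step 14 gives 22.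

Step 14. Conjugate addition of methoxide at C2 or hydrodebromination may outrun C-O bond formation at copper. Fallback: from 21, Miyaura borylation (B2pin2, PdCl2(dppf), KOAc, dioxane, 80 °C) gives the alkenyl boronate F7 and oxidation (NaBO3, THF-H2O) the diosphenol F8, whose enolic hydroxyl is methylated (MeI, K2CO3, acetone) to rejoin the route at 22.

**Further compounds**

F1 | step 7 | racemic cycloadduct (racemate of 12, same relative configuration) | C=CCC12C=C(O[Si](C)(C)C(C)(C)C)C(OC)(C(c3ccc(OC)c(OC)c3)C1C=O)C2(OC)OC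
F2 | step 7 | aminal of 12 with (1R,2R)-N,N'-dimethyl-1,2-diphenylethane-1,2-diamine (1,3-dimethyl-4,5-diphenylimidazolidin-2-yl at C7) | C=CC[C@]12C=C(O[Si](C)(C)C(C)(C)C)[C@](OC)([C@H](c3ccc(OC)c(OC)c3)[C@H]1C4N(C)[C@H](c5ccccc5)[C@@H](c6ccccc6)N4C)C2(OC)OC
F3 | step 13 | siloxycyclopropane: CH2 bridging C2 and C4 of 18 | C=CC[C@]12C3CC3(O[Si](C)(C)C(C)(C)C)[C@](OC)([C@H](c4ccc(OC)c(OC)c4)[C@H]1C)[C@H]2O[Si](C)(C)C(C)(C)C
F4 | step 13 | 2-chlorobicyclo[3.2.1]octan-4-one (C8 OTBS) | C=CC[C@]12C(Cl)CC(=O)[C@](OC)([C@H](c3ccc(OC)c(OC)c3)[C@H]1C)[C@H]2O[Si](C)(C)C(C)(C)C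
F5 | step 13 | bicyclo[3.2.1]oct-2-en-4-one (C8 OTBS) | C=CC[C@]12C=CC(=O)[C@](OC)([C@H](c3ccc(OC)c(OC)c3)[C@H]1C)[C@H]2O[Si](C)(C)C(C)(C)C
F6 | step 13 | 3-iodobicyclo[3.2.1]oct-2-en-4-one (C8 OTBS) | C=CC[C@]12C=C(I)C(=O)[C@](OC)([C@H](c3ccc(OC)c(OC)c3)[C@H]1C)[C@H]2O[Si](C)(C)C(C)(C)C
F7 | step 14 | 3-(pinacolatoboryl)bicyclo[3.2.1]oct-2-en-4-one (C8 OTBS) | C=CC[C@]12C=C(B3OC(C)(C)C(C)(C)O3)C(=O)[C@](OC)([C@H](c4ccc(OC)c(OC)c4)[C@H]1C)[C@H]2O[Si](C)(C)C(C)(C)C
F8 | step 14 | 3-hydroxybicyclo[3.2.1]oct-2-en-4-one, diosphenol (C8 OTBS) | C=CC[C@]12C=C(O)C(=O)[C@](OC)([C@H](c3ccc(OC)c(OC)c3)[C@H]1C)[C@H]2O[Si](C)(C)C(C)(C)C
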